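The runs are simulated from invented constants; scatter was added.

At early times Q in the theta run falls like a first-order lag: the readings give 15% at 15.0 h and 7% at 25.0 h.

| setting | theta | alpha | flask |
|---|---|---|---|
| Q | 0.50 M | 0.75 M | 0.50 M |
| L | 0.525 M | 0.525 M | 0.525 M |
| temperature | −20 °C | −35 °C | −20 °C |
| remark | the very flask that is asked about, followed so far | run made earlier |  |
| time |  |  | 8.0 d |

- theta (time / h: X / %, Q / %): 15.0: 25, 15; 25.0: 24, 7; 40.0: 25, 1; 72.0: 28, 0; 120: 29, 0; 192: 28, 1
- alpha (time / h: X / %, Q / %): 3.00: 3, 88; 10.0: 3, 70; 15.0: 3, 62; 30.0: 7, 44; 40.0: 10, 35; 48.0: 10, 27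

(standard deviation of a reading: 1.5 percentage points)

- noon: at 8.0 d add L, 50.0% of the amount charged, then wait 15 d
- summer: change nothing and wait 15 d more
- midnight: at 8.0 d raise the temperature by 20 K, then wait 15 d
- spring: at 8.0 d take out 90% of the D then present, then wait 15 d

* X, in percent of the Q first charged, at 8.0 d
* the option that brings most further X ("none" if no option brings more than 2 percentage points) (noon / summer / midnight / spring / none)
* X present, in percent of the Q first charged, after summer
* X present, in percent of the Q first charged, after spring

- additions bring no volume worth counting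

Two chemists read these runs, and both start from one reckoning. Call τ the Q time constant, the time in which Q falls by a factor e; if Q decays as exp(−t/τ), the theta reading at 25.0 h gives τ = 9.40 h. The time of looking, 8.0 d, is then 20.4 time constants, far longer than τ, and Q reads 1% at 192 h. So neither chemist expects further X from remaining Q in this flask.

The first chemist made the forecast and concludes: “X stays flat at about 28% from 72 to 192 h with Q gone, so the plateau comes from exhausted feed.” The forecast gives 28.3% now, 28.3% after summer, 28% after spring, and as best option none.

The second chemist looks at X per Q consumed. In the theta flask at 192 h, at −20 °C, it is 28.3%, and in the alpha run at 48.0 h, at −35 °C, it is 13.7%, so the theta flask shows about twice the share, though the two differ in Q as well, 0.50 M against 0.75 M. This chemist holds that the rest of the consumed Q stands in unread forms that can still turn into X when the temperature moves. The gap between the runs, 15 percentage points, is larger than the mark of 2 points, so this chemist names midnight, with its rise of 20 K.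

The simulation gives 26.3% now, 26.3% after summer and 26.3% after spring, so the forecast's three numbers stand within their margins. The best option is midnight, with 10 points further X, which is less than the gap the second chemist reckoned. The first chemist's view holds at constant temperature in this flask: noon brings 0 points, summer 0 points and spring 0 points.

    Q + L → J + D (k = 9.14 × 10⁻⁵ L mol⁻¹ s⁻¹, Ea = 60.0 kJ mol⁻¹)
    J ⇌ X (K = 4.20, k = 1.95 × 10⁻⁴ s⁻¹, Ea = 71.0 kJ mol⁻¹, ΔH = 16.0 kJ mol⁻¹)
    J ⇌ G (K = 2.00, k = 9.77 × 10⁻⁵ s⁻¹, Ea = 71.0 kJ mol⁻¹, ΔH = −30.0 kJ mol⁻¹)
    Q + J → E (k = 3.34 × 10⁻⁴ L mol⁻¹ s⁻¹, Ea = 44.0 kJ mol⁻¹)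
    (constants at −20 °C)

From τ, Q in the flask at 96.0 h should be 0.00367% of the charge, and the flask holds 0.00737%. At 192 h it holds Q 0% beside G 12.5% and J 6.26%, with L 31% left; Q is the limiting reagent. The neighbouring flask has 0.30 M of Q and the same L charge; keeping τ, it also stands 20.4 time constants in at 192 h. There it holds Q 0% with L 54% left, and X stands at 36.4%.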